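The acyl chain (ester carbonyl = C1) is disconnected at C10–C11, the sp3–sp3 bond two carbons beyond the C5≡C6–C7≡C8 diyne. The feature exploited is the C9–C10 ethano link on C8: with one sacrificial carboxyl carbon it is the CH2CH2CO2H of pent-4-ynoic acid. The precursor is therefore a mixed undeca-4,6-diynedioate carrying the complete furyl-diynol ester at one end and an N-hydroxyphthalimide (redox-active) ester at the other. In the last step a nickel-catalysed decarboxylative alkyl–alkyl Negishi coupling expels CO2, unveils C10 as a primary radical and joins it to C11 of [9-(furan-2-yl)nonyl]zinc bromide. Both furan rings are carried through untouched.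

Key step: step 13

Remark: the target has no stereocentre and no stereogenic double bond, so no stereocontrol is needed.
Remark: compounds 1, 2, 7, 8, 11, 14, 17 and 20 are assumed to be commercially available.

Step 1
Reactants: 1 prop-2-yn-1-ol; 2 1-bromododecane
Product: 4 pentadec-2-yn-1-ol, via dilithiated prop-2-yn-1-ol 3 (not isolated)
Conditions: n-BuLi (2.1 equiv), THF/DMPU, −78 → 0 °C; then 2, 0 °C → rt; H2O
Reagents that add atoms: none
Why: Double deprotonation gives the C,O-dilithio species, whose acetylide carbon is far more reactive than the alkoxide toward the primary bromide (SN2 alkylation of a lithium acetylide), so C-alkylation should dominate.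

Step 2
Reactants: 4 pentadec-2-yn-1-ol
Product: 5 pentadec-14-yn-1-ol
Conditions: NaH (5 equiv), H2N(CH2)3NH2, 70 °C; H2O quench
Reagents that add atoms: none
Why: Alkyne zipper reaction: the aminopropylamide base relays the triple bond along the chain by propargyl–allenyl prototropic shifts until it reaches the terminus, where irreversible acetylide formation makes the terminal alkyne the sink.

Step 3
Reactants: 5 pentadec-14-yn-1-ol
Product: 6 15-bromopentadec-14-yn-1-ol
Conditions: NBS (1.1 equiv), AgNO3 (10 mol %), acetone, rt
Reagents that add atoms: N-bromosuccinimide (O=C1CCC(=O)N1Br)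
Why: Silver-catalysed electrophilic bromination of the terminal alkyne via the silver acetylide; the primary alcohol is inert, and the bromination is placed on the furan-free partner.

Step 4
Reactants: 7 furan; 8 1-bromo-4-chlorobutane
Product: 10 2-(4-chlorobutyl)furan, via 2-furyllithium 9 (not isolated)
Conditions: n-BuLi, THF, −78 → 0 °C; then 8, −78 °C → rt
Reagents that add atoms: none
Why: Furan is lithiated at C2 (α-metalation) and 2-furyllithium displaces bromide much faster than chloride (SN2 alkylation), leaving the chloride as the handle for steps 5 and 11.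

Step 5
Reactants: 10 2-(4-chlorobutyl)furan; 11 lithium acetylide–ethylenediamine complex
Product: 12 2-(hex-5-yn-1-yl)furan
Conditions: DMSO, NaI (cat.), rt
Reagents that add atoms: none
Why: SN2 alkylation of lithium acetylide in DMSO with in-situ Finkelstein activation of the primary chloride; the 2-alkylfuran is stable to the basic medium.

Step 6
Reactants: 6 15-bromopentadec-14-yn-1-ol; 12 2-(hex-5-yn-1-yl)furan
Product: 13 21-(furan-2-yl)henicosa-14,16-diyn-1-ol
Conditions: CuCl (10 mol %), NH2OH·HCl, n-BuNH2, MeOH/THF/H2O, 0 °C → rt, slow addition of 6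
Reagents that add atoms: none
Why: Cadiot–Chodkiewicz coupling: the copper(I) acetylide of 12 reacts with the 1-bromoalkyne to give the unsymmetrical 1,3-diyne, hydroxylamine keeping copper in the +1 state so that oxidative homocoupling is suppressed.

Step 7
Reactants: 14 hex-5-ynoic acid
Product: 15 6-bromohex-5-ynoic acid
Conditions: Br2, KOH, H2O, 0 °C; then dil. HCl to pH 2
Reagents that add atoms: bromine (BrBr)
Why: Hypobromite (Straus-type) bromination of the terminal alkyne proceeds through acetylide/positive-bromine exchange in strongly basic water, where the carboxylate should not engage in halolactonisation.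

Step 8
Reactants: 15 6-bromohex-5-ynoic acid; 13 21-(furan-2-yl)henicosa-14,16-diyn-1-ol
Product: 16 21-(furan-2-yl)henicosa-14,16-diyn-1-yl 6-bromohex-5-ynoate
Conditions: EDC·HCl, DMAP (cat.), CH2Cl2, 0 °C → rt
Reagents that add atoms: none
Why: Steglich esterification under neutral conditions joins acid and alcohol without touching the furan, the diyne or the bromoalkyne.

Step 9
Reactants: 16 21-(furan-2-yl)henicosa-14,16-diyn-1-yl 6-bromohex-5-ynoate; 17 pent-4-ynoic acid
Product: 18 11-{[21-(furan-2-yl)henicosa-14,16-diyn-1-yl]oxy}-11-oxoundeca-4,6-diynoic acid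
Conditions: CuCl (10 mol %), NH2OH·HCl, n-BuNH2, THF/MeOH/H2O, 0 °C, 17 in excess, slow addition of 16; citric acid work-up
Reagents that add atoms: none
Why: Second Cadiot–Chodkiewicz coupling, with pent-4-ynoic acid entering as its ammonium carboxylate; low temperature and short contact time should spare the alkyl ester from aminolysis.

Step 10
Reactants: 18 11-{[21-(furan-2-yl)henicosa-14,16-diyn-1-yl]oxy}-11-oxoundeca-4,6-diynoic acid
Product: 19 1-(1,3-dioxoisoindolin-2-yl) 11-[21-(furan-2-yl)henicosa-14,16-diyn-1-yl] undeca-4,6-diynedioate
Conditions: N-hydroxyphthalimide, DIC, DMAP (cat.), CH2Cl2, rt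
Reagents that add atoms: N-hydroxyphthalimide (ON1C(=O)c2ccccc2C1=O)
Why: Carbodiimide-mediated esterification of the free acid gives the redox-active ester; the alkyl ester, diynes and furans are inert.

Step 11
Reactants: 10 2-(4-chlorobutyl)furan; 20 1,5-dibromopentane
Product: 22 2-(9-bromononyl)furan, via [4-(furan-2-yl)butyl]magnesium chloride 21 (not isolated)
Conditions: Mg turnings, BrCH2CH2Br (cat.), THF, reflux; then slow addition to 20 (3 equiv), Li2CuCl4 (3 mol %), THF, −10 → 0 °C; excess 20 removed by distillation
Reagents that add atoms: none
Why: Grignard formation from the primary chloride followed by Kochi-type copper-catalysed sp3–sp3 coupling at one C–Br bond of the dibromide joins the C4 and C5 units into the nonyl chain, the excess of dibromide favouring monoalkylation.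

Step 12
Reactants: 22 2-(9-bromononyl)furan
Product: 23 [9-(furan-2-yl)nonyl]zinc bromide
Conditions: Zn dust (1.5 equiv, activated with BrCH2CH2Br and TMSCl, cat.), LiCl (1.5 equiv), THF, 50 °C; decanted, titrated with I2 and kept as the THF solution of its LiCl complex
Reagents that add atoms: zinc ([Zn])
Why: LiCl-promoted direct oxidative insertion of activated zinc into the primary C–Br bond gives the monoalkylzinc bromide; the furan ring is inert to zinc and to the organozinc.

Step 13
Reactants: 19 1-(1,3-dioxoisoindolin-2-yl) 11-[21-(furan-2-yl)henicosa-14,16-diyn-1-yl] undeca-4,6-diynedioate; 23 [9-(furan-2-yl)nonyl]zinc bromide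
Product: 24 21-(furan-2-yl)henicosa-14,16-diyn-1-yl 19-(furan-2-yl)nonadeca-5,7-diynoate
Conditions: NiCl2·glyme (20 mol %), 4,4′-di-tert-butyl-2,2′-bipyridine (40 mol %), 23 (3 equiv, THF solution with LiCl), DMF, 25 °C; aq. NH4Cl
Reagents that add atoms: none
Why: Transmetalation from 23 gives an alkyl–Ni(I)(bipyridine) species that transfers one electron to the phthalimide unit of 19; the radical anion fragments with loss of phthalimide anion and CO2 to the primary C10 radical, which is captured at nickel, and C(sp3)–C(sp3) reductive elimination from dialkyl–Ni(III) forges C10–C11. The closest known reaction type is the nickel-catalysed decarboxylative Negishi alkyl–alkyl coupling of N-hydroxyphthalimide esters with alkylzinc reagents, applied here to a primary acid and a primary alkylzinc halide used in excess as its LiCl complex to keep transmetalation fast. No ring is closed and no stereocentre is created. The step needs chemoselectivity for the NHPI ester over the alkyl ester, the two 1,3-diynes and the furans: only the N-acyloxyphthalimide is reducible by single-electron transfer, alkylzinc halides do not add to esters at room temperature, and dialkyl-substituted internal alkynes should be poor substrates for carbozincation at 25 °C. The homopropargylic radical has no productive rearrangement (3-exo closure onto C8 is reversible and degenerate), and fast capture by nickel/bipyridine should limit β-hydride loss towards the conjugated ene-diyne.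

Compound list
1 | prop-2-yn-1-ol | C#CCO | starting material
2 | 1-bromododecane | CCCCCCCCCCCCBr | starting material
3 | dilithiated prop-2-yn-1-ol (C,O-dilithio) | [Li]C#CCO[Li] | intermediate
4 | pentadec-2-yn-1-ol | CCCCCCCCCCCCC#CCO | intermediate
5 | pentadec-14-yn-1-ol | C#CCCCCCCCCCCCCCO | intermediate
6 | 15-bromopentadec-14-yn-1-ol | BrC#CCCCCCCCCCCCCCO | intermediate
7 | furan | c1ccoc1 | starting material
8 | 1-bromo-4-chlorobutane | BrCCCCCl | starting material
9 | 2-furyllithium | [Li]c1ccco1 | intermediate
10 | 2-(4-chlorobutyl)furan | ClCCCCc1ccco1 | intermediate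
11 | lithium acetylide–ethylenediamine complex | [Li]C#C.NCCN | starting material
12 | 2-(hex-5-yn-1-yl)furan | C#CCCCCc1ccco1 | intermediate
13 | 21-(furan-2-yl)henicosa-14,16-diyn-1-ol | OCCCCCCCCCCCCCC#CC#CCCCCc1ccco1 | intermediate
14 | hex-5-ynoic acid | C#CCCCC(=O)O | starting material
15 | 6-bromohex-5-ynoic acid | BrC#CCCCC(=O)O | intermediate
16 | 21-(furan-2-yl)henicosa-14,16-diyn-1-yl 6-bromohex-5-ynoate | BrC#CCCCC(=O)OCCCCCCCCCCCCCC#CC#CCCCCc1ccco1 | intermediate
17 | pent-4-ynoic acid | C#CCCC(=O)O | starting material
18 | 11-{[21-(furan-2-yl)henicosa-14,16-diyn-1-yl]oxy}-11-oxoundeca-4,6-diynoic acid | OC(=O)CCC#CC#CCCCC(=O)OCCCCCCCCCCCCCC#CC#CCCCCc1ccco1 | intermediate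
19 | 1-(1,3-dioxoisoindolin-2-yl) 11-[21-(furan-2-yl)henicosa-14,16-diyn-1-yl] undeca-4,6-diynedioate | O=C(CCC#CC#CCCCC(=O)OCCCCCCCCCCCCCC#CC#CCCCCc1ccco1)ON1C(=O)c2ccccc2C1=O | intermediate
20 | 1,5-dibromopentane | BrCCCCCBr | starting material
21 | [4-(furan-2-yl)butyl]magnesium chloride | Cl[Mg]CCCCc1ccco1 | intermediate
22 | 2-(9-bromononyl)furan | BrCCCCCCCCCc1ccco1 | intermediate
23 | [9-(furan-2-yl)nonyl]zinc bromide | Br[Zn]CCCCCCCCCc1ccco1 | intermediate
24 | 21-(furan-2-yl)henicosa-14,16-diyn-1-yl 19-(furan-2-yl)nonadeca-5,7-diynoate | O=C(CCCC#CC#CCCCCCCCCCCCc1ccco1)OCCCCCCCCCCCCCC#CC#CCCCCc1ccco1 | target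

Total step count: 13
Longest linear sequence: 8 steps (1 → 2 → 3 → 6 → 8 → 9 → 10 → 13)

Steps most likely to fail

Step 13. Transmetalation from the monoalkylzinc halide to nickel may be slow, so that the C10 radical is lost to protodecarboxylation or dimerisation. Low-valent nickel may also be diverted by coordination to the two conjugated diynes, leading to carbozincation or oligomerisation, and the homopropargylic alkyl–nickel may undergo β-hydride elimination towards the ene-diyne. The fallback forms the same C10–C11 bond by a polar, copper-catalysed alkylation; it sets out from 16 and returns at 24. Cadiot–Chodkiewicz coupling of 16 with commercial but-3-yn-1-ol (C#CCCO; CuCl, NH2OH·HCl, n-BuNH2, 0 °C) should give 21-(furan-2-yl)henicosa-14,16-diyn-1-yl 10-hydroxydeca-5,7-diynoate F1. Appel bromination (CBr4, PPh3, CH2Cl2, 0 °C) should convert it into 21-(furan-2-yl)henicosa-14,16-diyn-1-yl 10-bromodeca-5,7-diynoate F2. Bromide 22 would be converted with magnesium turnings in THF into [9-(furan-2-yl)nonyl]magnesium bromide F3. Slow addition of this Grignard reagent to F2 with catalytic Li2CuCl4 in THF/NMP at −20 → 0 °C (Kochi-type alkyl–alkyl coupling, ester-tolerant at low temperature) should then give 24.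

Step 9. The bromoalkyne may homocouple through copper-mediated halogen exchange, the long-chain ester may undergo aminolysis by the primary amine, and copper may cycloisomerise pent-4-ynoic acid to its enol lactone; phase mixing of the lipophilic ester with the carboxylate may also be poor. The fallback carries the acid terminus through the coupling at the alcohol oxidation level; it sets out from 16 and returns at 18. Cadiot–Chodkiewicz coupling of 16 with commercial pent-4-yn-1-ol (C#CCCCO), a neutral and well-behaved partner, should give 21-(furan-2-yl)henicosa-14,16-diyn-1-yl 11-hydroxyundeca-5,7-diynoate F4. Direct oxidation of the primary alcohol to the acid with TEMPO (cat.)/PhI(OAc)2 in MeCN/aqueous pH 7 buffer should then give 18.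

Step 7. Under hypobromite the carboxylate may add to the activated alkyne (6-exo bromolactonisation), or oxidative degradation may compete with the acetylide bromination. The fallback masks the acid and uses silver-mediated electrophilic bromination; it sets out from 14 and returns at 15. Fischer esterification (MeOH, cat. H2SO4) should give methyl hex-5-ynoate F5. NBS/AgNO3 (cat.) in acetone should give methyl 6-bromohex-5-ynoate F6. Saponification with LiOH in THF/H2O at 0 °C, followed by acidification, should give 15.

Further compounds
F1 | step 13 | 21-(furan-2-yl)henicosa-14,16-diyn-1-yl 10-hydroxydeca-5,7-diynoate | OCCC#CC#CCCCC(=O)OCCCCCCCCCCCCCC#CC#CCCCCc1ccco1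
F2 | step 13 | 21-(furan-2-yl)henicosa-14,16-diyn-1-yl 10-bromodeca-5,7-diynoate | BrCCC#CC#CCCCC(=O)OCCCCCCCCCCCCCC#CC#CCCCCc1ccco1
F3 | step 13 | [9-(furan-2-yl)nonyl]magnesium bromide | Br[Mg]CCCCCCCCCc1ccco1
F4 | step 9 | 21-(furan-2-yl)henicosa-14,16-diyn-1-yl 11-hydroxyundeca-5,7-diynoate | OCCCC#CC#CCCCC(=O)OCCCCCCCCCCCCCC#CC#CCCCCc1ccco1
F5 | step 7 | methyl hex-5-ynoate | C#CCCCC(=O)OC
F6 | step 7 | methyl 6-bromohex-5-ynoate | BrC#CCCCC(=O)OC
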